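**Plan**

- Retrosynthesis: ring C is cut at O1–C2 and C2–C3 (oxidative chalcone cyclisation, then aldol), giving ring-B aldehyde 16 and ring-A acetophenone 19; the C8–prenyl bond of 19 is cut back to phloroacetophenone.
- Ring B is cut at C5'–C6' and C1'–C2'. Its C5'(OH), C4'(O), C3'(prenyl) and C2'(prenyl) map onto the ring oxygen, C2, C3, C4 and C5 of a 3-silyloxy-4,5-diprenylfuran, and C6'–C1'(CO2Me) is methyl propiolate.
- The furan is cut at O–C5 (cyclodehydration of a 1-hydroxy-2,4-diketone) and at the two C–C bonds to the central diketone carbon (acylation, prenylation).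
- Forward order: furanone ring, silyloxyfuran, ring B by [4+2] addition and bridge opening, chalcone, ring C; ring A is bought.
- Stereochemistry: the target has no stereocentre; the transient centres in 6, 11 and 21 are all destroyed later.

Key step: step 5

Assumption: during the bridge opening in step 5 the silyl group may shift to the neighbouring catechol oxygen; 12 is drawn as the 4-silyl ether, and both isomers give 13 in step 6.

**Route**

Step 1
Reactants: 1 4-methylpent-3-enoic acid; 2 1-(tert-butyldimethylsilyloxy)propan-2-one (commercial)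
Product: 4 1-(tert-butyldimethylsilyloxy)-7-methyloct-6-ene-2,4-dione, via acyl imidazole 3 (not isolated)
Conditions: 1, CDI, THF, rt; separately 2 (2.2 equiv), LiN(i-Pr)2 (2.2 equiv), THF, −78 °C; add solution of 3, −78 → −40 °C; AcOH quench
Reagents that add atoms: none
Why: Kinetic deprotonation of 2 on the methyl side, away from the bulky silyloxy group, followed by C-acylation of the lithium enolate by the acyl imidazole (crossed Claisen-type acylation) should give the 1,3-diketone, the second equivalent of enolate being taken up by the acidic product.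

Step 2
Reactants: 4 1-(tert-butyldimethylsilyloxy)-7-methyloct-6-ene-2,4-dione; 5 prenyl bromide
Product: 6 1-(tert-butyldimethylsilyloxy)-7-methyl-3-(3-methylbut-2-enyl)oct-6-ene-2,4-dione (racemic)
Conditions: K2CO3 (1.2 equiv), 5 (1.05 equiv), acetone, rt → 45 °C
Reagents that add atoms: none
Why: The stabilised 1,3-diketone enolate is alkylated at its central carbon by the soft allylic bromide (classical C-alkylation of a β-diketone), and one equivalent of halide limits double alkylation.

Step 3
Reactants: 6 1-(tert-butyldimethylsilyloxy)-7-methyl-3-(3-methylbut-2-enyl)oct-6-ene-2,4-dione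
Product: 8 4,5-bis(3-methylbut-2-enyl)furan-3(2H)-one, via hydroxy diketone 7 (not isolated)
Conditions: 1 M aq. HCl, THF, rt
Reagents that add atoms: none
Why: Acid removes the primary silyl ether, the freed hydroxyl adds to the C4 carbonyl (5-exo-trig) and the hemiketal dehydrates to the vinylogous ester, which is the standard 3(2H)-furanone synthesis from α'-hydroxy-1,3-diketones and is mild enough to leave the trisubstituted alkenes alone.

Step 4
Reactants: 8 4,5-bis(3-methylbut-2-enyl)furan-3(2H)-one
Product: 9 tert-butyldimethyl{[4,5-bis(3-methylbut-2-enyl)furan-3-yl]oxy}silane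
Conditions: TBSOTf (1.2 equiv), Et3N (2 equiv), CH2Cl2, 0 °C; rapid non-aqueous work-up, used crude
Reagents that add atoms: tert-butyldimethylsilyl triflate, CC(C)(C)[Si](C)(C)OS(=O)(=O)C(F)(F)F
Why: Soft enolisation of the ketone towards C2 is the only direction that gives an aromatic furan, so silyl enol ether formation with a silyl triflate and an amine base should deliver the 3-silyloxyfuran.

Step 5
Reactants: 9 tert-butyldimethyl{[4,5-bis(3-methylbut-2-enyl)furan-3-yl]oxy}silane; 10 methyl propiolate
Product: 12 methyl 4-(tert-butyldimethylsilyloxy)-5-hydroxy-2,3-bis(3-methylbut-2-enyl)benzoate, via oxanorbornadiene 11 (not isolated)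
Conditions: 10 (3 equiv), toluene, 70 °C, sealed vessel; then silica gel, CH2Cl2, rt if 11 persists
Reagents that add atoms: none
Why: The electron-rich diene of 9 adds the propiolate in a normal-demand, asynchronous [4+2] cycloaddition, an intermolecular closure that forms the six-membered carbocycle through the C5'–C6' and C1'–C2' bonds and gives 7-oxanorbornadiene 11. In 11 the bridging C2'–O bond is allylic to the silyl enol ether, so it ionises to a siloxy-stabilised cyclohexadienyl cation, and loss of the C5' proton gives the phenol; the prenylated bridgehead has no hydrogen to lose, so only the C5' phenol can form. The closest known reaction type is the Diels–Alder reaction of 3-alkoxy- and 3-silyloxyfurans with acetylenic esters followed by opening of the oxygen bridge to phenols. No stereocentre remains, since both bridgehead centres of racemic 11 vanish on aromatisation. The step needs one regiochemistry, ester carbon to the prenylated furan C5: the siloxy group places the largest HOMO coefficient on C2, which pairs with the β-carbon of the propiolate, and the alkyl group on C5 acts in the same direction.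

Step 6
Reactants: 12 methyl 4-(tert-butyldimethylsilyloxy)-5-hydroxy-2,3-bis(3-methylbut-2-enyl)benzoate
Product: 13 methyl 4,5-dihydroxy-2,3-bis(3-methylbut-2-enyl)benzoate
Conditions: Bu4NF (1.1 equiv), AcOH (1.1 equiv), THF, 0 °C, argon
Reagents that add atoms: none
Why: Fluoride cleaves the aryl silyl ether, and the acetic acid buffer keeps the catechol protonated so that it is not oxidised as its anion.

Step 7
Reactants: 13 methyl 4,5-dihydroxy-2,3-bis(3-methylbut-2-enyl)benzoate
Product: 14 methyl 4,5-bis(methoxymethoxy)-2,3-bis(3-methylbut-2-enyl)benzoate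
Conditions: MOMCl (3 equiv), i-Pr2NEt (4 equiv), Bu4NI (cat.), CH2Cl2, 0 → 40 °C
Reagents that add atoms: chloromethyl methyl ether, COCCl
Why: Williamson-type O-alkylation of both phenols with the reactive α-chloro ether gives base-stable acetals that survive the hydride, hydroxide and peroxide steps ahead.

Step 8
Reactants: 14 methyl 4,5-bis(methoxymethoxy)-2,3-bis(3-methylbut-2-enyl)benzoate
Product: 15 [4,5-bis(methoxymethoxy)-2,3-bis(3-methylbut-2-enyl)phenyl]methanol
Conditions: i-Bu2AlH (2.5 equiv), CH2Cl2, −78 → 0 °C; aq. KNaC4H4O6 (potassium sodium tartrate) work-up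
Reagents that add atoms: none
Why: Hydride reduction of the aryl ester to the benzylic alcohol leaves the acetals and the isolated alkenes untouched.

Step 9
Reactants: 15 [4,5-bis(methoxymethoxy)-2,3-bis(3-methylbut-2-enyl)phenyl]methanol
Product: 16 4,5-bis(methoxymethoxy)-2,3-bis(3-methylbut-2-enyl)benzaldehyde
Conditions: MnO2 (activated, 15 equiv), CH2Cl2, rt
Reagents that add atoms: none
Why: Activated MnO2 oxidises benzylic alcohols selectively to aldehydes without over-oxidation and does not attack the prenyl groups.

Step 10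
Reactants: 17 2,4,6-trihydroxyacetophenone; 5 prenyl bromide
Product: 18 1-[2,4,6-trihydroxy-3-(3-methylbut-2-enyl)phenyl]ethanone
Conditions: 5 (1.0 equiv), DBU (1.1 equiv), THF, 0 °C → rt
Reagents that add atoms: none
Why: The phloroglucinol-type phenoxide reacts as a carbon nucleophile at its ring position (known C-prenylation of acylphloroglucinols), the two free ring carbons are equivalent, and the stoichiometry limits a second alkylation.

Step 11
Reactants: 18 1-[2,4,6-trihydroxy-3-(3-methylbut-2-enyl)phenyl]ethanone
Product: 19 1-[2-hydroxy-4,6-bis(methoxymethoxy)-3-(3-methylbut-2-enyl)phenyl]ethanone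
Conditions: MOMCl (2.2 equiv), i-Pr2NEt (2.5 equiv), CH2Cl2, 0 °C
Reagents that add atoms: chloromethyl methyl ether, COCCl
Why: The para hydroxyl and the less hindered ortho hydroxyl are etherified, while the hydroxyl flanked by the prenyl and acetyl groups stays hydrogen-bonded to the carbonyl and is left free for the later ring closure (selective acetal protection of a chelated polyphenol).

Step 12
Reactants: 16 4,5-bis(methoxymethoxy)-2,3-bis(3-methylbut-2-enyl)benzaldehyde; 19 1-[2-hydroxy-4,6-bis(methoxymethoxy)-3-(3-methylbut-2-enyl)phenyl]ethanone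
Product: 20 (E)-1-[2-hydroxy-4,6-bis(methoxymethoxy)-3-(3-methylbut-2-enyl)phenyl]-3-[4,5-bis(methoxymethoxy)-2,3-bis(3-methylbut-2-enyl)phenyl]prop-2-en-1-one
Conditions: KOH (50% aq., excess), EtOH, 0 °C → rt
Reagents that add atoms: none
Why: Claisen–Schmidt condensation of the methyl ketone enolate with the non-enolisable aldehyde, followed by E1cB dehydration, gives the E-chalcone, and the acetals and prenyl groups are stable to hydroxide.

Step 13
Reactants: 20 (E)-1-[2-hydroxy-4,6-bis(methoxymethoxy)-3-(3-methylbut-2-enyl)phenyl]-3-[4,5-bis(methoxymethoxy)-2,3-bis(3-methylbut-2-enyl)phenyl]prop-2-en-1-one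
Product: 22 3-hydroxy-5,7-bis(methoxymethoxy)-2-[4,5-bis(methoxymethoxy)-2,3-bis(3-methylbut-2-enyl)phenyl]-8-(3-methylbut-2-enyl)chromen-4-one, via trans-dihydroflavonol 21 (not isolated)
Conditions: 30% aq. H2O2, NaOH (aq.), MeOH, 0 °C → rt
Reagents that add atoms: hydrogen peroxide, OO
Why: In the Algar–Flynn–Oyamada reaction the enone is oxygenated at the α-carbon by hydroperoxide, the free phenoxide closes the six-membered ring C at the β-carbon, and further alkaline peroxide dehydrogenates the 3-hydroxyflavanone, while the electron-rich prenyl alkenes are inert to the nucleophilic oxidant.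

Step 14
Reactants: 22 3-hydroxy-5,7-bis(methoxymethoxy)-2-[4,5-bis(methoxymethoxy)-2,3-bis(3-methylbut-2-enyl)phenyl]-8-(3-methylbut-2-enyl)chromen-4-one
Product: 23 Broussoflavonol G
Conditions: 3 M aq. HCl, MeOH, 45 °C, stopped as soon as the last acetal is gone
Reagents that add atoms: none
Why: The four aryl methoxymethyl acetals are cleaved by acid-catalysed transacetalisation to methanol under dilute conditions in which protonation of the trisubstituted prenyl alkenes is slow.

**Compound list**

1 | 4-methylpent-3-enoic acid | CC(C)=CCC(=O)O | starting material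
2 | 1-(tert-butyldimethylsilyloxy)propan-2-one | CC(=O)CO[Si](C)(C)C(C)(C)C | starting material
3 | 1-(imidazol-1-yl)-4-methylpent-3-en-1-one (not isolated) | CC(C)=CCC(=O)n1ccnc1 | intermediate
4 | 1-(tert-butyldimethylsilyloxy)-7-methyloct-6-ene-2,4-dione | CC(C)=CCC(=O)CC(=O)CO[Si](C)(C)C(C)(C)C | intermediate
5 | prenyl bromide (1-bromo-3-methylbut-2-ene) | CC(C)=CCBr | starting material
6 | 1-(tert-butyldimethylsilyloxy)-7-methyl-3-(3-methylbut-2-enyl)oct-6-ene-2,4-dione (racemic, epimerisable centre) | CC(C)=CCC(=O)C(CC=C(C)C)C(=O)CO[Si](C)(C)C(C)(C)C | intermediate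
7 | 1-hydroxy-7-methyl-3-(3-methylbut-2-enyl)oct-6-ene-2,4-dione (not isolated) | CC(C)=CCC(=O)C(CC=C(C)C)C(=O)CO | intermediate
8 | 4,5-bis(3-methylbut-2-enyl)furan-3(2H)-one | CC(C)=CCC1=C(CC=C(C)C)C(=O)CO1 | intermediate
9 | tert-butyldimethyl{[4,5-bis(3-methylbut-2-enyl)furan-3-yl]oxy}silane | CC(C)=CCc1occ(O[Si](C)(C)C(C)(C)C)c1CC=C(C)C | intermediate
10 | methyl propiolate | C#CC(=O)OC | starting material
11 | methyl 5-(tert-butyldimethylsilyloxy)-1,6-bis(3-methylbut-2-enyl)-7-oxabicyclo[2.2.1]hepta-2,5-diene-2-carboxylate (racemic, one enantiomer drawn, not isolated) | COC(=O)C1=C[C@@H]2O[C@@]1(CC=C(C)C)C(CC=C(C)C)=C2O[Si](C)(C)C(C)(C)C | intermediate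
12 | methyl 4-(tert-butyldimethylsilyloxy)-5-hydroxy-2,3-bis(3-methylbut-2-enyl)benzoate | COC(=O)c1cc(O)c(O[Si](C)(C)C(C)(C)C)c(CC=C(C)C)c1CC=C(C)C | intermediate
13 | methyl 4,5-dihydroxy-2,3-bis(3-methylbut-2-enyl)benzoate | COC(=O)c1cc(O)c(O)c(CC=C(C)C)c1CC=C(C)C | intermediate
14 | methyl 4,5-bis(methoxymethoxy)-2,3-bis(3-methylbut-2-enyl)benzoate | COCOc1cc(C(=O)OC)c(CC=C(C)C)c(CC=C(C)C)c1OCOC | intermediate
15 | [4,5-bis(methoxymethoxy)-2,3-bis(3-methylbut-2-enyl)phenyl]methanol | COCOc1cc(CO)c(CC=C(C)C)c(CC=C(C)C)c1OCOC | intermediate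
16 | 4,5-bis(methoxymethoxy)-2,3-bis(3-methylbut-2-enyl)benzaldehyde | COCOc1cc(C=O)c(CC=C(C)C)c(CC=C(C)C)c1OCOC | intermediate
17 | 2,4,6-trihydroxyacetophenone | CC(=O)c1c(O)cc(O)cc1O | starting material
18 | 1-[2,4,6-trihydroxy-3-(3-methylbut-2-enyl)phenyl]ethanone | CC(=O)c1c(O)cc(O)c(CC=C(C)C)c1O | intermediate
19 | 1-[2-hydroxy-4,6-bis(methoxymethoxy)-3-(3-methylbut-2-enyl)phenyl]ethanone | CC(=O)c1c(OCOC)cc(OCOC)c(CC=C(C)C)c1O | intermediate
20 | (E)-1-[2-hydroxy-4,6-bis(methoxymethoxy)-3-(3-methylbut-2-enyl)phenyl]-3-[4,5-bis(methoxymethoxy)-2,3-bis(3-methylbut-2-enyl)phenyl]prop-2-en-1-one | COCOc1cc(OCOC)c(C(=O)/C=C/c2cc(OCOC)c(OCOC)c(CC=C(C)C)c2CC=C(C)C)c(O)c1CC=C(C)C | intermediate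
21 | trans-3-hydroxy-5,7-bis(methoxymethoxy)-2-[4,5-bis(methoxymethoxy)-2,3-bis(3-methylbut-2-enyl)phenyl]-8-(3-methylbut-2-enyl)chroman-4-one (racemic, one enantiomer drawn, not isolated) | COCOc1cc([C@@H]2[C@H](C(=O)c3c(OCOC)cc(OCOC)c(CC=C(C)C)c3O2)O)c(CC=C(C)C)c(CC=C(C)C)c1OCOC | intermediate
22 | 3-hydroxy-5,7-bis(methoxymethoxy)-2-[4,5-bis(methoxymethoxy)-2,3-bis(3-methylbut-2-enyl)phenyl]-8-(3-methylbut-2-enyl)chromen-4-one | COCOc1cc(OCOC)c2c(=O)c(O)c(-c3cc(OCOC)c(OCOC)c(CC=C(C)C)c3CC=C(C)C)oc2c1CC=C(C)C | intermediate
23 | Broussoflavonol G, 2-[4,5-dihydroxy-2,3-bis(3-methylbut-2-enyl)phenyl]-3,5,7-trihydroxy-8-(3-methylbut-2-enyl)chromen-4-one | CC(C)=CCc1c(-c2oc3c(CC=C(C)C)c(O)cc(O)c3c(=O)c2O)cc(O)c(O)c1CC=C(C)C | target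

**Step count**

Total step count: 14.
Longest linear sequence: 12 steps (steps 1 to 9, then 12 to 14); steps 10 and 11 form the short branch to 19.

**Steps most likely to fail**

Step 5. The furan may add to the propiolate only through C2 in an open-chain conjugate addition without closing the second bond, the silyl enol ether may be lost by adventitious hydrolysis before cycloaddition, or the bridge may not open cleanly. The fallback sets out from 9 and uses an alkene dienophile with a built-in leaving group in place of the alkyne. Methyl 2-chloroacrylate has the same polarisation and should add in toluene at rt to 50 °C to give methyl 2-chloro-5-(tert-butyldimethylsilyloxy)-1,6-bis(3-methylbut-2-enyl)-7-oxabicyclo[2.2.1]hept-5-ene-2-carboxylate F1 as a mixture of epimers at the chlorinated carbon. Treatment with Bu4NF in THF, followed by DBU, removes the silyl group; the enolate expels the bridging oxygen, hydrogen chloride is eliminated, and the hydroxy dienone tautomerises to catechol 13. The route is rejoined at 13, before step 7.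

Step 13. The phenoxide may attack the α-carbon of the oxygenated enone and close a five-membered ring, giving an aurone instead of ring C; the 6'-alkoxy group and the crowded ring B both favour this. The fallback sets out from 20 and separates ring closure from C3 oxygenation. Oxidative cyclisation with catalytic I2 in DMSO at 110 °C should give the flavone 5,7-bis(methoxymethoxy)-2-[4,5-bis(methoxymethoxy)-2,3-bis(3-methylbut-2-enyl)phenyl]-8-(3-methylbut-2-enyl)chromen-4-one F2. C3 of this flavone is then lithiated with LiN(i-Pr)2 in THF at −78 °C, the anion is trapped with B(OMe)3, and the borate is oxidised with H2O2 and AcOH to the flavonol. The route is rejoined at 22, before step 14.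

Step 1. The enolate may deprotonate the doubly activated α-methylene of the acyl imidazole (ketene formation, migration of the double bond into conjugation) instead of adding to it, and 2 may be enolised in part on the silyloxy side. The fallback sets out from 1 and builds the diketone by hydration of an ynone. The acid is converted with CDI and MeNHOMe·HCl into N-methoxy-N,4-dimethylpent-3-enamide F3. Addition of the lithium acetylide of tert-butyldimethyl(prop-2-ynyloxy)silane (n-BuLi, THF, −78 °C) gives 1-(tert-butyldimethylsilyloxy)-7-methyloct-6-en-2-yn-4-one F4. Conjugate addition of Et2NH gives (E)-2-(diethylamino)-1-(tert-butyldimethylsilyloxy)-7-methylocta-2,6-dien-4-one F5, and hydrolysis in buffered aqueous AcOH/NaOAc liberates the 1,3-diketone. The route is rejoined at 4, before step 2.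

**Further compounds**

F1 | step 5 | methyl 2-chloro-5-(tert-butyldimethylsilyloxy)-1,6-bis(3-methylbut-2-enyl)-7-oxabicyclo[2.2.1]hept-5-ene-2-carboxylate (racemic, both epimers at C2) | COC(=O)C1(Cl)C[C@@H]2O[C@@]1(CC=C(C)C)C(CC=C(C)C)=C2O[Si](C)(C)C(C)(C)C
F2 | step 13 | 5,7-bis(methoxymethoxy)-2-[4,5-bis(methoxymethoxy)-2,3-bis(3-methylbut-2-enyl)phenyl]-8-(3-methylbut-2-enyl)chromen-4-one | COCOc1cc(OCOC)c2c(=O)cc(-c3cc(OCOC)c(OCOC)c(CC=C(C)C)c3CC=C(C)C)oc2c1CC=C(C)C
F3 | step 1 | N-methoxy-N,4-dimethylpent-3-enamide | CC(C)=CCC(=O)N(C)OC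
F4 | step 1 | 1-(tert-butyldimethylsilyloxy)-7-methyloct-6-en-2-yn-4-one | CC(C)=CCC(=O)C#CCO[Si](C)(C)C(C)(C)C
F5 | step 1 | (E)-2-(diethylamino)-1-(tert-butyldimethylsilyloxy)-7-methylocta-2,6-dien-4-one | CCN(CC)/C(CO[Si](C)(C)C(C)(C)C)=C/C(=O)CC=C(C)C
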